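**Retrosynthetic overview**
- The target comes from its quinone by reduction. The quinone comes from an α-chloro-α-quinonyl derivative of (+)-sclareolide by one acid-triggered cascade: lactone C8–O opening, 1,2-hydride shift from C9 to C8, loss of CO2. This makes the C9=C11(Cl) alkene and sets C8.
- Key step for the C11–aryl bond: 2,4-dimethoxyphenol is oxidatively dearomatised to a quinone monoacetal, and this aryl-cation equivalent is joined to the α-chloro ketene silyl acetal of sclareolide. Rearomatisation gives the ortho-hydroxyaryl group with the correct oxygen pattern.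
- The para oxygen is unmasked by oxidative demethylation to the quinone, which is also the acid-stable form of the arene for the cascade.
- Ring order: the trans-decalin (C5, C10) is taken intact from sclareolide. The six-membered carbocycle of the arene is dearomatised, then re-formed in the coupling. The lactone ring is opened and lost as CO2; no ring is built de novo.

Assumption: atoms are numbered as in drimane/sclareolide (C8 = lactone C–O carbon, C9 = ring-fusion CH, C11 = lactone α-carbon, C12 = lactone C=O; α = face opposite the C10 methyl), and 1-iodo-2,3,5-trimethoxybenzene (used only in a fallback) is taken as purchasable.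

**Step 1**
Reactants: 1 2,4-dimethoxybenzaldehyde
Product: 3 2,4-dimethoxyphenol, via 2,4-dimethoxyphenyl formate 2 (not isolated)
Conditions: mCPBA, CH2Cl2, rt; NaHCO3 wash; then K2CO3, MeOH, rt
Reagents that add atoms: 3-chloroperoxybenzoic acid, O=C(OO)c1cccc(Cl)c1
Why: Dakin-type Baeyer–Villiger oxidation in which the electron-rich aryl group migrates to oxygen to give formate 2, whose methanolysis frees the phenol (no stereocentre).

**Step 2**
Reactants: 3 2,4-dimethoxyphenol
Product: 4 2,4,4-trimethoxycyclohexa-2,5-dien-1-one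
Conditions: PhI(OAc)2, MeOH, 0 °C
Reagents that add atoms: methanol, CO
Why: Hypervalent-iodine oxidative dearomatisation of a 4-alkoxyphenol, the phenoxenium-type intermediate being trapped by methanol at the methoxy-bearing para carbon to give the quinone monoacetal (no stereocentre).

**Step 3**
Reactants: 5 (+)-sclareolide
Product: 7 11α-chlorosclareolide, via lithium enolate 6 (not isolated)
Conditions: LiHMDS, THF, −78 °C; cannulate into NCS, THF, −78 °C; NH4Cl
Reagents that add atoms: N-chlorosuccinimide, O=C1CCC(=O)N1Cl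
Why: Enolate α-chlorination in which NCS attacks enolate 6 on the α face, away from the axial C8 and C10 methyls; this C11 configuration is erased again in step 4.

**Step 4**
Reactants: 7 11α-chlorosclareolide; 4 2,4,4-trimethoxycyclohexa-2,5-dien-1-one
Product: 11 11β-chloro-11α-(2-hydroxy-3,5-dimethoxyphenyl)sclareolide, via lithium enolate 8 (not isolated), via silyl ketene acetal 9 (not isolated), via cyclohexadienone adduct 10 (not isolated)
Conditions: LiHMDS, TMSCl, THF, −78 °C; evaporate; then 4, TMSOTf (10 mol %), CH2Cl2, −78 to −40 °C; pH 7 buffer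
Reagents that add atoms: none
Why: Proposed new method: TMSOTf ionises acetal 4 to the 2,4-dimethoxyphenoxenium ion, whose only unsubstituted electrophilic carbon (C6, α to the carbonyl) is attacked by ketene acetal 9 from its α face (the β face is shielded by the axial C8 and C10 methyls), so that at C11 the aryl group ends α and chlorine β before enolisation of dienone 10 restores the arene; the closest known reactions are the Kita SN2′ coupling of quinone monoacetals with π-nucleophiles at the α-carbonyl carbon and the Noyori–Mukaiyama TMSOTf coupling of acetals with silyl enol ethers.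

**Step 5**
Reactants: 11 11β-chloro-11α-(2-hydroxy-3,5-dimethoxyphenyl)sclareolide
Product: 12 11β-chloro-11α-(6-methoxy-1,4-benzoquinon-2-yl)sclareolide
Conditions: PhI(OAc)2, MeCN/H2O (4:1), 0 °C
Reagents that add atoms: water, O
Why: Oxidative demethylation of a 4-methoxyphenol to the p-benzoquinone (water adds at the para carbon and methanol leaves), which removes the nucleophilic phenol before the acid step and leaves all stereocentres untouched.

**Step 6**
Reactants: 12 11β-chloro-11α-(6-methoxy-1,4-benzoquinon-2-yl)sclareolide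
Product: 15 2-[(E)-chloro((2S,4aS,8aS)-2,5,5,8a-tetramethyloctahydronaphthalen-1(2H)-ylidene)methyl]-6-methoxycyclohexa-2,5-diene-1,4-dione, via C8 carbocation 13 (not isolated), via C9 carbocation 14 (not isolated)
Conditions: TfOH (20 mol %), (CH2Cl)2, 60 °C
Reagents that add atoms: none
Why: Proposed new method: protonation opens the tertiary lactone C8–O bond to cation 13, H-9α migrates suprafacially to the α face of C8 (setting 8S with the methyl β) and the β-carboxy cation 14 loses CO2 from its α lobe, which turns the β-chlorine toward C8 and the quinonyl group toward C10 and so gives the E-alkene; the closest known reactions are the acid equilibration of sclareolide through its C8 cation and the acid-catalysed Grob-type decarboxylation of β,γ-unsaturated acids and γ-lactones via β-carboxy carbocations.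

**Step 7**
Reactants: 15 2-[(E)-chloro((2S,4aS,8aS)-2,5,5,8a-tetramethyloctahydronaphthalen-1(2H)-ylidene)methyl]-6-methoxycyclohexa-2,5-diene-1,4-dione
Product: 16 2-[(E)-chloro((2S,4aS,8aS)-2,5,5,8a-tetramethyloctahydronaphthalen-1(2H)-ylidene)methyl]-6-methoxybenzene-1,4-diol
Conditions: Na2S2O4, EtOAc/H2O, rt, Ar
Reagents that add atoms: none
Why: Dithionite reduction of the quinone to the hydroquinone, which touches neither the vinyl chloride nor any stereocentre.

**Compound list**
1 | 2,4-dimethoxybenzaldehyde | COc1ccc(C=O)c(OC)c1 | starting material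
2 | 2,4-dimethoxyphenyl formate | COc1ccc(OC=O)c(OC)c1 | intermediate
3 | 2,4-dimethoxyphenol | COc1ccc(O)c(OC)c1 | intermediate
4 | 2,4,4-trimethoxycyclohexa-2,5-dien-1-one (quinone monoacetal) | COC1=CC(OC)(OC)C=CC1=O | intermediate
5 | (+)-sclareolide, (3aR,5aS,9aS,9bR)-3a,6,6,9a-tetramethyldecahydronaphtho[2,1-b]furan-2(1H)-one | O=C1C[C@H]2[C@@](C)(CC[C@H]3C(C)(C)CCC[C@]23C)O1 | starting material
6 | lithium enolate of sclareolide | [Li+].[O-]C1=C[C@H]2[C@@](C)(CC[C@H]3C(C)(C)CCC[C@]23C)O1 | intermediate
7 | 11α-chlorosclareolide (11S) | O=C1[C@@H](Cl)[C@H]2[C@@](C)(CC[C@H]3C(C)(C)CCC[C@]23C)O1 | intermediate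
8 | lithium enolate of 7 | [Li+].[O-]C1=C(Cl)[C@H]2[C@@](C)(CC[C@H]3C(C)(C)CCC[C@]23C)O1 | intermediate
9 | 11-chloro ketene trimethylsilyl acetal of sclareolide | C[Si](C)(C)OC1=C(Cl)[C@H]2[C@@](C)(CC[C@H]3C(C)(C)CCC[C@]23C)O1 | intermediate
10 | 11β-chloro-11α-(3,5-dimethoxy-2-oxocyclohexa-3,5-dien-1-yl)sclareolide (ring CH not controlled, one epimer drawn; lost on enolisation) | O=C1[C@@](Cl)([C@@H]4C=C(OC)C=C(OC)C4=O)[C@H]2[C@@](C)(CC[C@H]3C(C)(C)CCC[C@]23C)O1 | intermediate
11 | 11β-chloro-11α-(2-hydroxy-3,5-dimethoxyphenyl)sclareolide (11S) | O=C1[C@@](Cl)(c4cc(OC)cc(OC)c4O)[C@H]2[C@@](C)(CC[C@H]3C(C)(C)CCC[C@]23C)O1 | intermediate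
12 | 11β-chloro-11α-(6-methoxy-1,4-benzoquinon-2-yl)sclareolide (11S) | O=C1[C@@](Cl)(C4=CC(=O)C=C(OC)C4=O)[C@H]2[C@@](C)(CC[C@H]3C(C)(C)CCC[C@]23C)O1 | intermediate
13 | ring-opened C8 carbocation (free carboxylic acid, 9α-H) | OC(=O)[C@@](Cl)(C4=CC(=O)C=C(OC)C4=O)[C@H]2[C+](C)CC[C@H]3C(C)(C)CCC[C@]23C | intermediate
14 | C9 carbocation after the 1,2-hydride shift (8α-H, 8β-methyl) | OC(=O)[C@@](Cl)(C4=CC(=O)C=C(OC)C4=O)[C+]2[C@@H](C)CC[C@H]3C(C)(C)CCC[C@]23C | intermediate
15 | 2-[(E)-chloro((2S,4aS,8aS)-2,5,5,8a-tetramethyloctahydronaphthalen-1(2H)-ylidene)methyl]-6-methoxycyclohexa-2,5-diene-1,4-dione | COC1=CC(=O)C=C(/C(Cl)=C2/[C@@H](C)CC[C@H]3C(C)(C)CCC[C@]23C)C1=O | intermediate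
16 | 2-[(E)-chloro((2S,4aS,8aS)-2,5,5,8a-tetramethyloctahydronaphthalen-1(2H)-ylidene)methyl]-6-methoxybenzene-1,4-diol | COc1cc(O)cc(/C(Cl)=C2/[C@@H](C)CC[C@H]3C(C)(C)CCC[C@]23C)c1O | target

**Totals**
Total steps: 7. Longest linear sequence: 6 steps (1 → 3 → 4 → 11 → 12 → 15 → 16). The sclareolide branch is 5 steps.

**Steps most likely to fail**

Step 4. A quaternary, chlorine-bearing carbon must attack the phenoxenium ion. Possible failures are ipso attack at the methoxy-bearing para carbon, protodesilylation of 9, or attack from the wrong face. The face matters because only the 11β-Cl/11α-aryl epimer is expected to give the E-alkene in step 6. Fallback: set out from 7 and make ketene acetal 9 as before, but arylate it under copper catalysis (Cu(OTf)2 10 mol %, CH2Cl2, rt) with (mesityl)(2,3,5-trimethoxyphenyl)iodonium triflate F1. F1 is made in one pot from 1-iodo-2,3,5-trimethoxybenzene, mesitylene, mCPBA and TfOH. The Cu(III)–aryl is again delivered to the α face and gives 11β-chloro-11α-(2,3,5-trimethoxyphenyl)sclareolide F2. Ceric ammonium nitrate in MeCN/H2O then removes the two para-disposed methyl groups oxidatively and rejoins the route at 12.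

Step 6. The C8 cation may only eliminate or re-lactonise. The electron-poor C9 cation may suffer methyl migration from C10 before CO2 is lost. The E/Z ratio rests on the rotamer argument. Fallback: set out from 12 and stop the acid treatment early (Tf2NH 5 mol %, CH2Cl2, −20 °C) at the tetrasubstituted β,γ-unsaturated acid, (S)-2-chloro-2-(6-methoxy-1,4-benzoquinon-2-yl)-2-[(4aS,8aS)-2,5,5,8a-tetramethyl-3,4,4a,5,6,7,8,8a-octahydronaphthalen-1-yl]acetic acid F3. F3 is isolated and decarboxylated thermally (mesitylene, 150 °C) through the concerted six-membered retro-ene transition state. The carboxyl proton is handed to the less hindered α face of C8 without a free C9 cation, and the route is rejoined at 15.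

Step 5. The oxidation is run on a substrate with a tertiary benzylic chloride next to a free phenol, which may lose HCl to an ortho-quinone methide. Fallback: set out from 11 and change the order. First run the acid fragmentation on the electron-rich phenol (TfOH, (CH2Cl)2, 40 °C), where the aryl group assists the hydride shift. This gives 2-[(E)-chloro((2S,4aS,8aS)-2,5,5,8a-tetramethyloctahydronaphthalen-1(2H)-ylidene)methyl]-4,6-dimethoxyphenol F4. Then oxidise F4 with PhI(OAc)2 in MeCN/H2O to rejoin the route at 15.

**Further compounds**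
F1 | step 4 | (mesityl)(2,3,5-trimethoxyphenyl)iodonium triflate | COc1cc(OC)c(OC)c([I+]c2c(C)cc(C)cc2C)c1.[O-]S(=O)(=O)C(F)(F)F
F2 | step 4 | 11β-chloro-11α-(2,3,5-trimethoxyphenyl)sclareolide | O=C1[C@@](Cl)(c4cc(OC)cc(OC)c4OC)[C@H]2[C@@](C)(CC[C@H]3C(C)(C)CCC[C@]23C)O1
F3 | step 6 | (S)-2-chloro-2-(6-methoxy-1,4-benzoquinon-2-yl)-2-[(4aS,8aS)-2,5,5,8a-tetramethyl-3,4,4a,5,6,7,8,8a-octahydronaphthalen-1-yl]acetic acid | OC(=O)[C@@](Cl)(C4=CC(=O)C=C(OC)C4=O)C2=C(C)CC[C@H]3C(C)(C)CCC[C@]23C
F4 | step 5 | 2-[(E)-chloro((2S,4aS,8aS)-2,5,5,8a-tetramethyloctahydronaphthalen-1(2H)-ylidene)methyl]-4,6-dimethoxyphenol | COc1cc(OC)cc(/C(Cl)=C2/[C@@H](C)CC[C@H]3C(C)(C)CCC[C@]23C)c1O
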